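The ratio to look at first is the run time over the half-life of the starting material, 0.966, which is just under one.

    second nucleophile + intermediate → other capture product (k1 = 0.039 M⁻¹ s⁻¹)
    first nucleophile + intermediate → target (k2 = 0.056 M⁻¹ s⁻¹)
    starting material → intermediate (k3 = 9.3 × 10⁻⁴ s⁻¹)
    intermediate → side product (k4 = 0.0019 s⁻¹)
    crystals ⇌ target, rate k5*(cs5 - [target]) while solid is left; crystals form when [target] > cs5 (cs5 = 0.27 M, k5 = 0.056 s⁻¹)
    solid second nucleophile ⇌ second nucleophile, rate k6*(cs6 - [second nucleophile]) while solid is left; crystals form when [second nucleophile] > cs6 (cs6 = 30 mM, k6 = 6.7 × 10⁻⁴ s⁻¹)

common to all: starting material 0.40 M; solid second nucleophile 0.380 M; time 12 min
- epsilon: first nucleophile 0.420 M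
- gamma: first nucleophile 0.630 M
- alpha: first nucleophile 0.940 M

* which of these there is most of at the end, counted by the starting material in it, epsilon (target / starting material / intermediate / side product)
* which of these there is most of at the end, counted by the starting material in it, gamma (target / starting material / intermediate / side product)
* which of these there is most of at the end, counted by the starting material in it, alpha (target / starting material / intermediate / side product)
* final amount of the leader among these, as a percentage of the starting material charged, in epsilon
* final amount of the leader among these, as a percentage of the starting material charged, in gamma
* final amount of the leader among these, as a percentage of the starting material charged, in alpha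

- what is said of target includes crystals
- crystals, solid second nucleophile is a solid; its amount is given per volume of the solution
- at the start none of the solid second nucleophile is in solution
- run time (epsilon): 12 min

We build the flask one process at a time. First we keep the main step, the turning of starting material into intermediate, with rate constant k = 9.3 × 10⁻⁴ s⁻¹; its rate holds no nucleophile. This gives the survival fraction S = exp(−kt), which at the run time t = 12 min comes to 51.2%, the part of the charged starting material not yet turned. So 48.8% has left, which is less than S, and this is the ceiling for intermediate and its products taken together.

Next we add capture by the first nucleophile. In epsilon the half-life of intermediate by this step, with the charge as it stands, is 0.49 min, far shorter than the 12 min of starting material. In epsilon we therefore expect intermediate near its quasi-steady state, with the main step rate-limiting for target. Capture draws on intermediate, so S does not move.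

Then we add the loss to side product, which divides the ceiling. The first nucleophile falls during the run, so we replace its curve by a mean. At most 0.195 M of first nucleophile is consumed in epsilon, and taking off half of that bound gives an estimated mean of 0.322 M and a capture share of 90.5%. Between the charge and the lowest possible end value the share runs from 92.5% to 86.9%, so the mean errs by a few points. Counting the intermediate still standing as if it had already been captured or lost, our estimate of the amount of target in epsilon is about 44.2%.

The rest changes little. The target ceiling of 0.195 M stays below the solubility 0.27 M, so no crystals are expected. Second nucleophile dissolves to at most 0.0145 M, and in epsilon we reckon its capture far slower than capture by the first nucleophile at its mean. Gamma and alpha carry more first nucleophile, but that charge stands in the capture step and not in the main step, so we carry the same S to them.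

The forecast names starting material for epsilon, starting material for gamma and starting material for alpha, at 51.2%, 51.2% and 51.2%, and calls the decay “a simple first-order step that does not depend on the nucleophile charge”.

The simulation gives starting material, starting material and starting material in the lead, at 51.2% in epsilon, 51.2% in gamma and 51.2% in alpha. Target comes nearest in alpha, at 45.7%, which is 5.5 percentage points short of the leader. Raising S to the power of reading time over run time carries it to alpha read at 50 min, where it gives 6.15%. That reading of alpha holds 6.14% starting material, with target in the lead at 88.7%.

All constants were set for the occasion; the run is a simulation.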